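Ring C is disconnected at O1–C8a and C4–C4a, so ring A enters as an aryne and the O1–C2–C3–C4 chain, with both stereocentres already in place, enters as one acyclic piece. A fluoride-triggered annulation joins 3,5-bis(benzyloxy)benzyne to the caesium alkoxide of an anti β-silyloxy-α-benzyloxy thioester. The alkoxide oxygen adds to the aryne and the resulting aryl anion acylates itself on the thioester, closing the chromanone in one operation. The step exploits the C5 oxygen of ring A, which flanks C4a and fixes the aryne regiochemistry. The thioester comes from an anti-selective catalytic Mukaiyama aldol; debenzylation and selective 7-O-alkylation finish the target.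

Key step: step 6

Assumption: compounds 1, 6, 10 and 17 are taken as purchasable, and the (S)-diamine is taken to steer the benzyloxy enolate to the same face of aldehyde 10 as it does with benzaldehyde.

Step 1
Reactants: 1 3,5-bis(benzyloxy)phenol
Product: 2 3,5-bis(benzyloxy)-2-bromophenol
Conditions: NBS (1.0 equiv), CH2Cl2, −78 °C to 0 °C
Reagents that add atoms: N-bromosuccinimide, O=C1CCC(=O)N1Br
Why: Electrophilic aromatic bromination of a phloroglucinol-type ring, held to one equivalent at low temperature, should go ortho to the free hydroxyl (C2, less hindered than C4 between the two benzyloxy groups and reached by hydrogen-bonded NBS).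

Step 2
Reactants: 2 3,5-bis(benzyloxy)-2-bromophenol
Product: 5 3,5-bis(benzyloxy)-2-(trimethylsilyl)phenyl trifluoromethanesulfonate, via aryl trimethylsilyl ether 3 (not isolated), via lithium silylphenoxide 4 (not isolated)
Conditions: HMDS, THF, 65 °C, evaporate; n-BuLi, THF, −100 °C to −78 °C; Tf2O, −100 °C to rt
Reagents that add atoms: hexamethyldisilazane, C[Si](C)(C)N[Si](C)(C)C; trifluoromethanesulfonic anhydride, O=S(=O)(OS(=O)(=O)C(F)(F)F)C(F)(F)F
Why: This is the standard route to o-silylaryl triflate aryne precursors: O-silylation, bromine–lithium exchange with 1,3 O-to-C silyl migration (retro-Brook rearrangement), then triflation of the phenoxide, all faster at −100 °C than attack on the benzyl ethers.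

Step 3
Reactants: 6 2-(benzyloxy)acetyl chloride
Product: 7 S-ethyl 2-(benzyloxy)ethanethioate
Conditions: EtSH, pyridine, CH2Cl2, 0 °C to rt
Reagents that add atoms: ethanethiol, CCS
Why: Nucleophilic acyl substitution of an acid chloride by a thiol in the presence of pyridine is a routine thioester synthesis.

Step 4
Reactants: 7 S-ethyl 2-(benzyloxy)ethanethioate
Product: 9 (Z)-2-(benzyloxy)-1-(ethylsulfanyl)-1-(trimethylsilyloxy)ethene, via lithium thioester enolate 8 (not isolated)
Conditions: LDA, THF, −78 °C; TMSCl, −78 °C to rt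
Reagents that add atoms: chlorotrimethylsilane, C[Si](C)(C)Cl
Why: Kinetic deprotonation of the thioester through a cyclic six-membered transition state followed by O-silylation should give mainly the (Z)-silyl ketene thioacetal (benzyloxy cis to sulfur), the geometry the anti aldol requires.

Step 5
Reactants: 9 (Z)-2-(benzyloxy)-1-(ethylsulfanyl)-1-(trimethylsilyloxy)ethene; 10 4-(benzyloxy)benzaldehyde
Product: 11 S-ethyl (2R,3R)-2-(benzyloxy)-3-[4-(benzyloxy)phenyl]-3-[(trimethylsilyl)oxy]propanethioate
Conditions: Sn(OTf)2 (20 mol %), (S)-1-ethyl-2-(piperidin-1-ylmethyl)pyrrolidine (22 mol %), EtCN, −78 °C, slow addition of 9 and 10; pH 7 buffer work-up, Et3N-deactivated silica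
Reagents that add atoms: none
Why: In this Mukaiyama aldol under a chiral Sn(OTf)2–diamine Lewis acid (divalent tin), coordination of the benzyloxy oxygen to tin enforces the anti relationship, the (S)-diamine directs the enolate to the si face of the aldehyde so that both new centres are R, and silyl transfer to the tin aldolate turns the catalyst over and leaves the adduct as its trimethylsilyl ether.

Step 6
Reactants: 5 3,5-bis(benzyloxy)-2-(trimethylsilyl)phenyl trifluoromethanesulfonate; 11 S-ethyl (2R,3R)-2-(benzyloxy)-3-[4-(benzyloxy)phenyl]-3-[(trimethylsilyl)oxy]propanethioate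
Product: 15 (2R,3R)-3,5,7-tris(benzyloxy)-2-[4-(benzyloxy)phenyl]-2,3-dihydro-4H-chromen-4-one, via aryne 12 (not isolated), via caesium alkoxide 13 (not isolated), via aryl caesium 14 (not isolated)
Conditions: CsF (5 equiv), 18-crown-6 (0.2 equiv), THF, 0 °C to rt, 5 in excess (2 equiv); then dilute HCl work-up
Reagents that add atoms: none
Why: Proposed new method: fluoride removes both trimethylsilyl groups, giving aryne 12 and, with no proton source present, caesium alkoxide 13; the alkoxide oxygen adds to the aryne carbon that becomes C8a, and aryl anion 14, formed at the future C4a, attacks the thioester carbonyl and expels ethanethiolate, so O1–C8a and C4–C4a form in one operation. The closest known reactions are the fluoride-mediated annulation of arynes with methyl salicylates to xanthones and the aryne ring expansion of β-lactams to 2,3-dihydroquinolin-4-ones; new here is an aliphatic alkoxide, released from its silyl ether, as the nucleophilic end. Ring C closes by a 6-exo-trig acyl substitution. No stereocentre is created: C2 and C3 are carried over from 11 because none of their bonds is broken, and the weakly basic thiolate leaving group should not enolise C3 of the product. The step needs regioselective addition across the aryne, secured by the benzyloxy group next to the aryne bond (the future C5 oxygen), which sends the nucleophile to the distal carbon and places the carbanion ortho to oxygen, as with 3-alkoxyarynes in general. It also needs acylation to outrun protonation of 14 and aryne capture to outrun retro-aldol of 13, which the proton-free medium, the reactive thioester and the excess of 5 are meant to secure.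

Step 7
Reactants: 15 (2R,3R)-3,5,7-tris(benzyloxy)-2-[4-(benzyloxy)phenyl]-2,3-dihydro-4H-chromen-4-one
Product: 16 (2R,3R)-3,5,7-trihydroxy-2-(4-hydroxyphenyl)-2,3-dihydro-4H-chromen-4-one (aromadendrin)
Conditions: H2 (1 atm), Pd/C (10 %), EtOAc/MeOH, rt
Reagents that add atoms: none
Why: Catalytic hydrogenolysis cleaves all four benzyl ethers under neutral conditions that leave the ketone, the cyclic C2–O1 ether and both stereocentres of the trans-dihydroflavonol untouched, as is usual for benzylated flavanonols.

Step 8
Reactants: 17 2-methyl-2-vinyloxirane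
Product: 18 (E)-4-chloro-2-methylbut-2-en-1-ol
Conditions: TiCl4, CH2Cl2, −85 °C; aqueous work-up
Reagents that add atoms: titanium tetrachloride, Cl[Ti](Cl)(Cl)Cl
Why: Lewis acid-mediated SN2' (1,4) opening of the vinyl epoxide, with chloride delivered to the vinyl terminus of the titanium-bound allylic cation, is a known and strongly (E)-selective entry to this chlorohydrin, and any minor (Z)-isomer is removed by chromatography.

Step 9
Reactants: 16 (2R,3R)-3,5,7-trihydroxy-2-(4-hydroxyphenyl)-2,3-dihydro-4H-chromen-4-one; 18 (E)-4-chloro-2-methylbut-2-en-1-ol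
Product: 19 (2R,3R)-3,5-dihydroxy-7-{[(2E)-4-hydroxy-3-methylbut-2-en-1-yl]oxy}-2-(4-hydroxyphenyl)-2,3-dihydro-4H-chromen-4-one
Conditions: K2CO3 (1.1 equiv), KI (cat.), acetone, rt to 40 °C, argon
Reagents that add atoms: none
Why: In this Williamson ether synthesis carbonate ionises only the most acidic phenol, the 7-hydroxyl para to the carbonyl (the 5-hydroxyl is chelated to C4=O, the 4'-hydroxyl is less acidic, the two alcohols stay neutral), and SN2 displacement at the primary allylic chloride keeps the (E) geometry and touches no stereocentre.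

Compound list
1 | 3,5-bis(benzyloxy)phenol | Oc1cc(OCc2ccccc2)cc(OCc2ccccc2)c1 | starting material
2 | 3,5-bis(benzyloxy)-2-bromophenol | Oc1cc(OCc2ccccc2)cc(OCc2ccccc2)c1Br | intermediate
3 | [3,5-bis(benzyloxy)-2-bromophenoxy]trimethylsilane | C[Si](C)(C)Oc1cc(OCc2ccccc2)cc(OCc2ccccc2)c1Br | intermediate (not isolated)
4 | lithium 3,5-bis(benzyloxy)-2-(trimethylsilyl)phenoxide | [Li+].[O-]c1cc(OCc2ccccc2)cc(OCc2ccccc2)c1[Si](C)(C)C | intermediate (not isolated)
5 | 3,5-bis(benzyloxy)-2-(trimethylsilyl)phenyl trifluoromethanesulfonate | C[Si](C)(C)c1c(OS(=O)(=O)C(F)(F)F)cc(OCc2ccccc2)cc1OCc1ccccc1 | intermediate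
6 | 2-(benzyloxy)acetyl chloride | O=C(Cl)COCc1ccccc1 | starting material
7 | S-ethyl 2-(benzyloxy)ethanethioate | CCSC(=O)COCc1ccccc1 | intermediate
8 | lithium (Z)-2-(benzyloxy)-1-(ethylsulfanyl)ethen-1-olate | [Li+].CCS/C([O-])=C\OCc1ccccc1 | intermediate (not isolated)
9 | (Z)-2-(benzyloxy)-1-(ethylsulfanyl)-1-(trimethylsilyloxy)ethene | CCS/C(O[Si](C)(C)C)=C\OCc1ccccc1 | intermediate
10 | 4-(benzyloxy)benzaldehyde | O=Cc1ccc(OCc2ccccc2)cc1 | starting material
11 | S-ethyl (2R,3R)-2-(benzyloxy)-3-[4-(benzyloxy)phenyl]-3-[(trimethylsilyl)oxy]propanethioate | C[Si](C)(C)O[C@H](c1ccc(OCc2ccccc2)cc1)[C@@H](OCc1ccccc1)C(=O)SCC | intermediate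
12 | 3,5-bis(benzyloxy)benzyne (1,2-didehydro-3,5-bis(benzyloxy)benzene) | C1#CC(OCc2ccccc2)=CC(OCc2ccccc2)=C1 | intermediate (not isolated)
13 | caesium (1R,2R)-2-(benzyloxy)-1-[4-(benzyloxy)phenyl]-3-(ethylsulfanyl)-3-oxopropan-1-olate | [Cs+].[O-][C@H](c1ccc(OCc2ccccc2)cc1)[C@@H](OCc1ccccc1)C(=O)SCC | intermediate (not isolated)
14 | S-ethyl (2R,3R)-2-(benzyloxy)-3-[4-(benzyloxy)phenyl]-3-[3,5-bis(benzyloxy)-2-caesiophenoxy]propanethioate (aryl anion, caesium salt) | [Cs+].[C-]1=C(OCc2ccccc2)C=C(OCc2ccccc2)C=C1O[C@H](c1ccc(OCc2ccccc2)cc1)[C@@H](OCc1ccccc1)C(=O)SCC | intermediate (not isolated)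
15 | (2R,3R)-3,5,7-tris(benzyloxy)-2-[4-(benzyloxy)phenyl]-2,3-dihydro-4H-chromen-4-one | C(c1ccccc1)Oc1cc(OCc3ccccc3)c2c(c1)O[C@H](c1ccc(OCc3ccccc3)cc1)[C@@H](OCc1ccccc1)C2=O | intermediate
16 | (2R,3R)-3,5,7-trihydroxy-2-(4-hydroxyphenyl)-2,3-dihydro-4H-chromen-4-one (aromadendrin) | Oc1cc(O)c2c(c1)O[C@H](c1ccc(O)cc1)[C@@H](O)C2=O | intermediate
17 | 2-methyl-2-vinyloxirane (racemic) | C=CC1(C)CO1 | starting material
18 | (E)-4-chloro-2-methylbut-2-en-1-ol | C/C(=C\CCl)CO | intermediate
19 | (2R,3R)-3,5-dihydroxy-7-{[(2E)-4-hydroxy-3-methylbut-2-en-1-yl]oxy}-2-(4-hydroxyphenyl)-2,3-dihydro-4H-chromen-4-one | C/C(=C\COc1cc(O)c2c(c1)O[C@H](c1ccc(O)cc1)[C@@H](O)C2=O)CO | target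

Total step count: 9. Longest linear sequence: 6 steps (steps 3, 4, 5, 6, 7, 9).

Steps most likely to fail

Step 6. The aryl anion may be protonated before it acylates, which would stop at the simple aryl ether. The caesium alkoxide may fragment by retro-aldol, or close onto its own thioester, before it meets the aryne. The fallback uses the known insertion of arynes into the C–O bond of carboxylic acids. It sets out from 11 and comes back at 15. Thioester and silyl ether are hydrolysed (LiOH, H2O2, THF/H2O, 0 °C, acidic work-up) to (2R,3R)-2-(benzyloxy)-3-[4-(benzyloxy)phenyl]-3-hydroxypropanoic acid F1. F1 is heated with 5 and CsF in THF in a sealed tube: the carboxylate oxygen adds to the same aryne carbon and the acyl group migrates to the neighbouring carbon. O1–C8a and C4–C4a are therefore still formed together, giving (2R,3R)-2-(benzyloxy)-1-[2,4-bis(benzyloxy)-6-hydroxyphenyl]-3-[4-(benzyloxy)phenyl]-3-hydroxypropan-1-one F2. Acid-promoted cyclodehydration (BF3·OEt2, CH2Cl2, 0 °C) ionises the 4-benzyloxybenzylic alcohol. Capture by the phenol, under thermodynamic control from the C3 substituent, should give trans-configured 15.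

Step 5. Catalytic turnover may be slow with the electron-rich aldehyde, so that an uncatalysed silyl-triflate pathway erodes the enantio- and anti-selectivity, and the silyl ether may be lost on isolation. The fallback replaces catalyst control by auxiliary control followed by inversion. It sets out from 10 and comes back at 11. A boron-mediated oxazolidinone syn-aldol (Evans aldol; Bu2BOTf, Et3N, CH2Cl2, −78 °C to 0 °C) joins 10 to commercial (R)-4-benzyl-3-[2-(benzyloxy)acetyl]oxazolidin-2-one, O=C(COCc1ccccc1)N1C(=O)OC[C@H]1Cc1ccccc1. It gives (R)-4-benzyl-3-{(2R,3S)-2-(benzyloxy)-3-[4-(benzyloxy)phenyl]-3-hydroxypropanoyl}oxazolidin-2-one F3. Mitsunobu inversion of the benzylic carbinol (4-nitrobenzoic acid, PPh3, DIAD, THF, 0 °C) gives (1R,2R)-3-[(R)-4-benzyl-2-oxooxazolidin-3-yl]-2-(benzyloxy)-1-[4-(benzyloxy)phenyl]-3-oxopropyl 4-nitrobenzoate F4. Excess LiSEt (EtSH, n-BuLi, THF, 0 °C) displaces the auxiliary and removes the nitrobenzoate, giving S-ethyl (2R,3R)-2-(benzyloxy)-3-[4-(benzyloxy)phenyl]-3-hydroxypropanethioate F5. Silylation (TMSCl, imidazole, CH2Cl2) then gives 11.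

Step 9. Alkylation may also occur at the 4'-hydroxyl or twice, and the carbonate may cause ring opening, epimerisation or aerial dehydrogenation of the dihydroflavonol. The fallback is a base-free Tsuji–Trost allylic etherification. It sets out from 16 and comes back at 19. Compound 16 and vinyl epoxide 17 are treated with Pd(PPh3)4 (zerovalent palladium) in THF at 0 °C to rt. The π-allylpalladium alkoxide deprotonates only the most acidic 7-hydroxyl, and the phenoxide attacks the unsubstituted allyl terminus to give 19 directly. No new compound is made on this way (F0). The E/Z ratio of this opening is less secure than in step 8, so the geometry of 19 would have to be checked.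

Further compounds
F1 | step 6 | (2R,3R)-2-(benzyloxy)-3-[4-(benzyloxy)phenyl]-3-hydroxypropanoic acid | O[C@H](c1ccc(OCc2ccccc2)cc1)[C@@H](OCc1ccccc1)C(=O)O
F2 | step 6 | (2R,3R)-2-(benzyloxy)-1-[2,4-bis(benzyloxy)-6-hydroxyphenyl]-3-[4-(benzyloxy)phenyl]-3-hydroxypropan-1-one | O[C@H](c1ccc(OCc2ccccc2)cc1)[C@@H](OCc1ccccc1)C(=O)c1c(O)cc(OCc2ccccc2)cc1OCc1ccccc1
F3 | step 5 | (R)-4-benzyl-3-{(2R,3S)-2-(benzyloxy)-3-[4-(benzyloxy)phenyl]-3-hydroxypropanoyl}oxazolidin-2-one | O[C@@H](c1ccc(OCc2ccccc2)cc1)[C@@H](OCc1ccccc1)C(=O)N1C(=O)OC[C@H]1Cc1ccccc1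
F4 | step 5 | (1R,2R)-3-[(R)-4-benzyl-2-oxooxazolidin-3-yl]-2-(benzyloxy)-1-[4-(benzyloxy)phenyl]-3-oxopropyl 4-nitrobenzoate | O=C(O[C@H](c1ccc(OCc2ccccc2)cc1)[C@@H](OCc1ccccc1)C(=O)N1C(=O)OC[C@H]1Cc1ccccc1)c1ccc(cc1)[N+](=O)[O-]
F5 | step 5 | S-ethyl (2R,3R)-2-(benzyloxy)-3-[4-(benzyloxy)phenyl]-3-hydroxypropanethioate | O[C@H](c1ccc(OCc2ccccc2)cc1)[C@@H](OCc1ccccc1)C(=O)SCC
F0 | step 9 | none | none
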